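At 3.0 h you read this flask, so until then keep it closed and stirred. It holds solid substrate at 0.12 M with 0.500 equiv of reagent; the solid dissolves into starting material, and target forms in solution.

| flask | solid substrate | reagent | remark | time |
|---|---|---|---|---|
| Monday's | 0.080 M | 0.50 equiv | run made earlier |  |
| Friday's | 0.18 M | 0.50 equiv | run made earlier |  |
| Wednesday's | 0.12 M | 0.25 equiv | run made earlier |  |
| flask | 0.12 M | 0.500 equiv |  | 3.0 h |

| run | time / h | target / % | starting material / % |
|---|---|---|---|
| Monday's | 0.167 | 2 | 3 |
| Monday's | 0.500 | 9 | 5 |
| Monday's | 0.833 | 13 | 7 |
| Monday's | 1.33 | 23 | 16 |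
| Monday's | 2.00 | 28 | 25 |
| Monday's | 2.50 | 29 | 34 |
| Friday's | 0.417 | 4 | 2 |
| Friday's | 0.833 | 8 | 1 |
| Friday's | 1.33 | 13 | 3 |
| Friday's | 1.50 | 13 | 7 |
| Friday's | 2.00 | 17 | 5 |
| Friday's | 2.50 | 17 | 7 |
| Wednesday's | 0.200 | 3 | 3 |
| Wednesday's | 0.333 | 2 | 1 |
| Wednesday's | 0.667 | 12 | 4 |
| Wednesday's | 1.33 | 14 | 13 |
| Wednesday's | 2.50 | 13 | 27 |

(each reading ± 2 percentage points)

- given per volume of solution although it is solid: solid substrate
- at the start none of the solid substrate is in solution
- starting material is what solid substrate becomes in solution
- starting material means what is dissolved; the solid is not counted in it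

- amount of target at 3.0 h, in percent of the solid substrate charged
- concentration of starting material in solution at 50 min, in percent of saturation
- the change that raises the amount of target at 3.0 h, in percent of the solid substrate charged most ("none" if none brings more than 2 percentage points) (alpha / beta / gamma / none)
- amount of target at 3.0 h, in percent of the solid substrate charged, after gamma

- alpha: doubling the solubility of the solid substrate, all else as stated
- beta: doubling the amount of reagent, all else as stated
- gamma: doubling the dissolution coefficient of the solid substrate, all else as stated

Target flattens late in the earlier runs: Monday's last readings are 28% and 29%, Friday's 17% and 17%. I turn each last reading into a concentration. Monday gives [target] = 0.0232 M from [reagent] = 0.0400 M, and Friday gives 0.0306 M from 0.0900 M.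

On logarithmic axes, two points give a slope. I read 0.341 for the reagent gain, the slope of late [target] against charged [reagent]. It is a reading: both runs hold 0.50 equiv, so solid substrate moves with [reagent] between them, and each percentage behind it carries a scatter of 2 percentage points.

This flask has [reagent] = 0.0600 M, between those two runs, so I expect 22.2% of target. Don't add reagent expecting a proportional return: the gain is less than 1, so on this slope doubling it multiplies target by 1.27.

The forecast gives 24% (20% to 28%), more than my figure, with 8% of saturation at 50 min, 30% after gamma and beta as the best change, a choice of which it says that it “holds under either explanation” of the lost reagent.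

    starting material + 2 reagent → side product (k = 950 M⁻² h⁻¹)
    starting material + reagent → target (k = 120 M⁻¹ h⁻¹)
    2 reagent → self-condensation product (k = 6.00 M⁻¹ h⁻¹)
    solid substrate ⇌ starting material, rate k4*(cs4 - [starting material]) while solid is left; crystals form when [starting material] > cs4 (solubility = 0.0620 M, k = 0.430 h⁻¹)

The flask gives 24.9% at 3.0 h, with starting material at 8.84% of saturation at 50 min, beta as the best change, gaining 5.4 points, and 28.0% after gamma. Reagent is the limiting reagent in this flask: 0.42% of its charge stands at 3.00 h. Carrying the reagent gain from that result to the neighbouring flask with 1.20 equiv of reagent gives 33.6%. That neighbouring flask holds 31.1% of target at 3.0 h.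

(All runs were generated by integration on assumed constants, noise included.)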